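## Retrosynthetic overview
1. Target 13 comes from endoperoxide 11 by O–O and O–Si cleavage. Both new C–O bonds (C3–O, C6–O) and both new stereocentres arise in one dye-sensitised 1O2 [4+2] addition to diene 10.
2. Diene 10 comes from the allylic cis-diol 6 by 1,4-dehydration (sulfenate→sulfoxide [2,3] shift, then syn-elimination), with 4-OH capped as SiEt3.
3. Diol 6 comes from (−)-shikimic acid 1: CO2H → CH2OH, and benzoates placed on O5 and O7 while the cis-3,4-diol sits in an acetonide.
4. Rings: the carbocycle is bought with 1, and C4 and C5 are kept. The dioxolane is closed in Step 1 and opened in Step 3. The 2,3-dioxabicyclo[2.2.2]octene is closed and opened in Step 5.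

Assumption and convention: the target is taken exactly as the SMILES, i.e. 3S,4R,5R,6R. Shikimate numbering is kept throughout (C1 carries C7, C2 is the ring CH next to C3). "Upper face" is the face of 3-OH/4-OH of 1, and "lower face" is that of 5-OH.

## Route

Step 1
Reactants: 1 (−)-shikimic acid
Product: 3 methyl (3R,4S,5R)-3,4-O-isopropylideneshikimate, via methyl shikimate 2 (not isolated)
Conditions: MeOH, TsOH·H2O (5 mol %), reflux; evaporate; 2,2-dimethoxypropane, acetone, rt
Reagents that add atoms: methanol, CO; 2,2-dimethoxypropane, COC(C)(C)OC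
Why: Fischer esterification followed by transketalisation, which can only bridge the cis-3,4-diol, so 5-OH stays free and no stereocentre is touched.

Step 2
Reactants: 3 methyl (3R,4S,5R)-3,4-O-isopropylideneshikimate
Product: 4 (3R,4S,5R)-1-(hydroxymethyl)-3,4-O-isopropylidenecyclohex-1-ene-3,4,5-triol
Conditions: iBu2AlH (4 equiv), CH2Cl2, −78 to 0 °C; H2O/aq. NaOH work-up
Reagents that add atoms: none
Why: 1,2-hydride reduction of the conjugated ester with excess iBu2AlH gives the primary allylic alcohol and leaves the alkene, the acetonide and all stereocentres alone.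

Step 3
Reactants: 4 (3R,4S,5R)-1-(hydroxymethyl)-3,4-O-isopropylidenecyclohex-1-ene-3,4,5-triol
Product: 6 [(3R,4R,5R)-5-(benzoyloxy)-3,4-dihydroxycyclohex-1-en-1-yl]methyl benzoate, via acetonide dibenzoate 5 (not isolated)
Conditions: BzCl (2.4 equiv), pyridine, 4-(dimethylamino)pyridine (5 mol %), 0 °C to rt; evaporate; AcOH/H2O 4:1, 55 °C
Reagents that add atoms: benzoyl chloride, O=C(Cl)c1ccccc1
Why: O-acylation of the only two free hydroxyls is followed by acid hydrolysis of the cis-fused dioxolane, under which benzoates survive and the trans-vicinal O5→O4 acyl shift is slow.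

Step 4
Reactants: 6 [(3R,4R,5R)-5-(benzoyloxy)-3,4-dihydroxycyclohex-1-en-1-yl]methyl benzoate
Product: 10 [(4R,5R)-5-(benzoyloxy)-4-(triethylsilyloxy)cyclohexa-1(6),2-dien-1-yl]methyl benzoate, via O3-sulfenate 7 (not isolated), via C1-sulfoxide 8 (not isolated), via dienol 9 (not isolated)
Conditions: 2,4-(O2N)2C6H3SCl (1.05 equiv), Et3N (5 equiv), CH2Cl2, 0 to 40 °C; then Et3SiOTf (2.5 equiv), −20 °C; Et3N-deactivated silica
Reagents that add atoms: triethylsilyl trifluoromethanesulfonate, CC[Si](CC)(CC)OS(=O)(=O)C(F)(F)F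
Why: O-sulfenylation of the more accessible allylic 3-OH triggers a suprafacial Mislow–Evans-type [2,3] shift to the upper-face C1 sulfoxide, whose syn-elimination (electron-poor aryl group, C6–H rather than the oxygen-bearing C7–H) is a net 1,4-dehydration that erases C3 and leaves C4 and C5 untouched, and the dienol is silylated at once to stop acyl shift and aromatisation.

Step 5
Reactants: 10 [(4R,5R)-5-(benzoyloxy)-4-(triethylsilyloxy)cyclohexa-1(6),2-dien-1-yl]methyl benzoate
Product: 13 [(3S,4R,5R,6R)-5-(benzoyloxy)-3,4,6-trihydroxycyclohex-1-en-1-yl]methyl benzoate, via endoperoxide 11 (not isolated), via silyl ether diol 12 (not isolated)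
Conditions: O2 (1 atm), 5,10,15,20-tetraphenylporphyrin (0.5 mol %), CH2Cl2, −78 °C, white LED; then thiourea (2.2 equiv), MeOH, −78 °C to rt; then 1 M aq. HCl, 0 °C
Reagents that add atoms: dioxygen, O=O
Why: Proposed new method: a π-facially selective singlet-oxygen [4+2] photooxygenation of a non-symmetric arene trans-dihydrodiol whose two allylic oxygens are deliberately mismatched (donor O–SiEt3 on the upper face at C4, acceptor O–benzoate on the lower face at C5, and no free 4-OH that would hydrogen-bond 1O2 to the wrong face), in which the electrophilic 1O2, building negative charge on oxygen in the transition state, avoids the electron-rich pseudoaxial silyl ether oxygen and the SiEt3 bulk next to C3, keeps the better σ-donor C4–O bond anti to the forming C3–O bond, and turns 5-OBz toward the small O–O bridge rather than toward the CH2OBz-bearing etheno bridge, so both C–O bonds form on the lower face (expected d.r. at least 5:1) and set C3 (S) and C6 (R) cis to each other and to 5-OBz, after which thiourea cleaves only O–O with retention and dilute HCl removes SiEt3; the closest known reaction type is endoperoxide formation and thiourea reduction of C2-symmetric trans-5,6-diacyloxycyclohexa-1,3-dienes (conduritol F route) and anti-selective photooxygenation of cis-diol acetonides.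

## Compound list
1 | (−)-shikimic acid = (3R,4S,5R)-3,4,5-trihydroxycyclohex-1-ene-1-carboxylic acid | OC(=O)C1=C[C@@H](O)[C@@H](O)[C@H](O)C1 | starting material
2 | methyl (3R,4S,5R)-shikimate | COC(=O)C1=C[C@@H](O)[C@@H](O)[C@H](O)C1 | intermediate
3 | methyl (3R,4S,5R)-3,4-O-isopropylideneshikimate (5-OH free) | COC(=O)C1=C[C@H]2OC(C)(C)O[C@H]2[C@H](O)C1 | intermediate
4 | (3R,4S,5R)-1-(hydroxymethyl)-3,4-O-isopropylidenecyclohex-1-ene-3,4,5-triol | OCC1=C[C@H]2OC(C)(C)O[C@H]2[C@H](O)C1 | intermediate
5 | 5,7-di-O-benzoate of 4 (3R,4S,5R) | O=C(OCC1=C[C@H]2OC(C)(C)O[C@H]2[C@H](OC(=O)c2ccccc2)C1)c1ccccc1 | intermediate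
6 | [(3R,4R,5R)-5-(benzoyloxy)-3,4-dihydroxycyclohex-1-en-1-yl]methyl benzoate (3-OH and 4-OH on the upper face, 5-OBz on the lower face) | O=C(OCC1=C[C@@H](O)[C@@H](O)[C@H](OC(=O)c2ccccc2)C1)c1ccccc1 | intermediate
7 | 3-O-(2,4-dinitrophenylsulfenyl) derivative of 6 (3R,4S,5R) | O=C(OCC1=C[C@@H](OSc2ccc(cc2[N+](=O)[O-])[N+](=O)[O-])[C@@H](O)[C@H](OC(=O)c2ccccc2)C1)c1ccccc1 | intermediate
8 | [(1R,4R,5R)-5-(benzoyloxy)-1-(2,4-dinitrophenylsulfinyl)-4-hydroxycyclohex-2-en-1-yl]methyl benzoate (S on the upper face, configuration at sulfur not defined) | O=C(OC[C@]1(S(=O)c2ccc(cc2[N+](=O)[O-])[N+](=O)[O-])C=C[C@@H](O)[C@H](OC(=O)c2ccccc2)C1)c1ccccc1 | intermediate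
9 | [(4R,5R)-5-(benzoyloxy)-4-hydroxycyclohexa-1(6),2-dien-1-yl]methyl benzoate | O=C(OCC1=C[C@@H](OC(=O)c2ccccc2)[C@H](O)C=C1)c1ccccc1 | intermediate
10 | [(4R,5R)-5-(benzoyloxy)-4-(triethylsilyloxy)cyclohexa-1(6),2-dien-1-yl]methyl benzoate | O=C(OCC1=C[C@@H](OC(=O)c2ccccc2)[C@H](O[Si](CC)(CC)CC)C=C1)c1ccccc1 | intermediate
11 | [(3S,4S,5R,6R)-5-(benzoyloxy)-3,6-epidioxy-4-(triethylsilyloxy)cyclohex-1-en-1-yl]methyl benzoate (O–O bridge on the lower face) | O=C(OCC1=C[C@H](O3)[C@@H](O[Si](CC)(CC)CC)[C@H](OC(=O)c2ccccc2)[C@@H]1O3)c1ccccc1 | intermediate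
12 | [(3S,4R,5R,6R)-5-(benzoyloxy)-3,6-dihydroxy-4-(triethylsilyloxy)cyclohex-1-en-1-yl]methyl benzoate | O=C(OCC1=C[C@H](O)[C@@H](O[Si](CC)(CC)CC)[C@H](OC(=O)c2ccccc2)[C@@H]1O)c1ccccc1 | intermediate
13 | [(3S,4R,5R,6R)-5-(benzoyloxy)-3,4,6-trihydroxycyclohex-1-en-1-yl]methyl benzoate (3-OH, 5-OBz and 6-OH on the lower face, 4-OH on the upper face) | O=C(OCC1=C[C@H](O)[C@@H](O)[C@H](OC(=O)c2ccccc2)[C@@H]1O)c1ccccc1 | target

## Step count and risks
Total steps: 5. Longest linear sequence: 5 (1 → 13).

**Step 5 (the proposed new step).** The risk is that the facial ratio is low or reversed. The fallback sets out from dienol 9 and comes back at 13.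
- Step 4 is stopped before the silyl triflate is added, and 9 is isolated.
- The cycloaddition is replaced by the known palladium-catalysed cis-1,4-diacetoxylation of 1,3-dienes: Pd(OAc)2 (5 mol %), LiCl (0.2 equiv), LiOAc, 1,4-benzoquinone, acetone/AcOH, rt.
- Divalent palladium binds the diene on the upper face, next to the free 4-OH and away from 5-OBz.
- With chloride on the metal, both acetates attack from outside, anti to palladium. This places them on the lower face and gives the 3,6-di-O-acetate of 13 F1.
- HCl in MeOH (0 °C to rt) then methanolyses the two acetates much faster than the benzoates and gives 13.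

**Step 4.** The risks are aromatisation of the dienol, addition of the sulfenyl chloride to the diene, and elimination toward C7. The fallback sets out from 6 and comes back at 9, and from there at 10.
- 1,1'-Carbonyldiimidazole in CH2Cl2 closes the 3,4-cyclic carbonate of 6 F2.
- Pd(PPh3)4 (2 mol %) in THF at rt follows. Zerovalent palladium ionises the allylic C3–O bond of the cyclic carbonate faster than either benzoate.
- CO2 leaves, and the C4 alkoxide takes H-6 from the π-allyl complex (decarboxylative 1,4-elimination) to give 9.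
- Dienol 9 is capped with Et3SiOTf/2,6-lutidine to give 10.

**Step 3.** The risks are O5→O4 benzoyl shift and partial ester loss during the acidic acetonide cleavage. The fallback sets out from 2 and comes back at 6, with no acid step.
- Step 1 is stopped after the esterification, and methyl shikimate 2 is isolated.
- iBu2AlH (6 equiv, THF, −78 to 0 °C) gives (3R,4S,5R)-1-(hydroxymethyl)cyclohex-1-ene-3,4,5-triol F3.
- PhB(OH)2 with azeotropic drying in pyridine/toluene masks only the cis-diol, giving the 3,4-O-phenylboronate of F3 F4.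
- BzCl in pyridine gives the 5,7-di-O-benzoate of F4 F5.
- Neutral exchange with pinacol at rt releases 6.

## Further compounds
F1 | step 5 | 3,6-di-O-acetate of 13 | O=C(OCC1=C[C@H](OC(C)=O)[C@@H](O)[C@H](OC(=O)c2ccccc2)[C@@H]1OC(C)=O)c1ccccc1
F2 | step 4 | 3,4-cyclic carbonate of 6 | O=C(OCC1=C[C@H]2OC(=O)O[C@H]2[C@H](OC(=O)c2ccccc2)C1)c1ccccc1
F3 | step 3 | (3R,4S,5R)-1-(hydroxymethyl)cyclohex-1-ene-3,4,5-triol | OCC1=C[C@@H](O)[C@@H](O)[C@H](O)C1
F4 | step 3 | 3,4-O-phenylboronate of F3 | OCC1=C[C@H]2OB(c3ccccc3)O[C@H]2[C@H](O)C1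
F5 | step 3 | 5,7-di-O-benzoate of F4 | O=C(OCC1=C[C@H]2OB(c3ccccc3)O[C@H]2[C@H](OC(=O)c3ccccc3)C1)c1ccccc1
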